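**Retrosynthetic overview**

1. The pyran ring (one C–O and one C–C bond) is closed last by an inverse-demand oxa-Diels–Alder reaction between the Z-trisubstituted C4=C5 alkene of (1S,9R)-isocaryophyllene 30 and a 4-methylidene-1,2-dione made in the flask from the hirsutane diosphenol 16 and formaldehyde.
2. Ring C of 16 is annulated onto ring B by allylation, Wacker oxidation and aldol condensation. Rings A and B are made together from bicyclo[2.2.2]octenone 9 by an oxa-di-π-methane rearrangement, in which ring A is the cyclohexene ring C1–C6 of 9 contracted to the cyclopentane C1–C5.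
3. The enabling feature is the β,γ-enone C7(=O)–C1–C6=C5 of 9: the sp3 bridgehead C1 is held rigidly between carbonyl and alkene. The quaternary C2(CH3)CO2H is set before by an endo Diels–Alder reaction of a masked o-benzoquinone with methyl methacrylate, followed by resolution.
4. Partner 30: the Z alkene comes from ring opening of 4-methyl-3,6-dihydro-2H-pyran, C1 from SAMP-hydrazone alkylation of 3,3-dimethylcyclobutanone, the nine-membered ring from a titanium-mediated keto ester cyclisation, and the methylidene from a Wittig reaction.
5. Order of ring formation: bicyclo[2.2.2]octenone, then rings A and B (key step), then ring C; separately the nine-membered ring onto the purchased cyclobutane; the pyran ring last.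

Key step: step 5

Remark on the target: the terpene half has C1 S, C9 R and a cis pyran/cyclononane junction. It therefore derives from the Z alkene of the series enantiomeric to commercial β-caryophyllene and isocaryophyllene (1R,9S), so this partner is made by synthesis (steps 11 to 18).
Remark on step 4: which amine antipode crystallises with the needed acid is empirical; whichever one delivers that acid as the less soluble salt is used.
Remark on locants: locants in names and Why lines are those of the compound named. For 4 to 9: C7 ketone, C1 and C4 bridgeheads, C5=C6 alkene with the methyl on C6, C2 quaternary.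

**Route**

Step 1
Reactants: 1 2-methoxy-5-methylphenol; 2 methyl methacrylate
Product: 4 racemic methyl 8,8-dimethoxy-2,6-dimethyl-7-oxobicyclo[2.2.2]oct-5-ene-2-carboxylate (CO2Me on the side of the C5=C6 bridge), via masked o-benzoquinone 3 (not isolated)
Conditions: PhI(OAc)2 (1.2 equiv), MeOH, 2 (20 equiv), 0 °C to 50 °C
Reagents that add atoms: methanol, CO
Why: Oxidative dearomatisation by the hypervalent iodine reagent in methanol gives dienone 3, which methacrylate traps in a Diels–Alder reaction with the orientation typical of masked o-benzoquinones, the substituted dienophile carbon bonding to the diene end next to the carbonyl and the ester lying under the diene (endo, anti to the ketone bridge), which sets C2 relative to C1 and C4.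

Step 2
Reactants: 4 racemic dimethoxy keto ester
Product: 5 racemic methyl 2,6-dimethyl-7-oxobicyclo[2.2.2]oct-5-ene-2-carboxylate
Conditions: SmI2 (5 equiv), THF/MeOH, 0 °C to 23 °C
Reagents that add atoms: none
Why: Samarium diiodide reduction of an α-alkoxy ketone (electron transfer then β-elimination of methoxide, twice) should remove both methoxy groups without touching ester, alkene or stereocentres.

Step 3
Reactants: 5 racemic keto ester
Product: 6 racemic 2,6-dimethyl-7-oxobicyclo[2.2.2]oct-5-ene-2-carboxylic acid
Conditions: LiOH·H2O, THF/MeOH/H2O, 60 °C; then 1 M HCl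
Reagents that add atoms: lithium hydroxide, [Li+].[OH-]
Why: Saponification of the hindered ester; the only ketone α-hydrogen at a stereocentre sits at a bridgehead and cannot enolise, so nothing epimerises.

Step 4
Reactants: 6 racemic keto acid; 7 1-phenylethylamine of the appropriate handedness
Product: 8 1-phenylethylammonium (1S,2S,4R)-2,6-dimethyl-7-oxobicyclo[2.2.2]oct-5-ene-2-carboxylate
Conditions: 7 (1.0 equiv), EtOAc/EtOH, fractional crystallisation to constant rotation
Reagents that add atoms: none
Why: Classical resolution through diastereomeric ammonium carboxylates of different solubility fixes the absolute configuration of C1, C2 and C4, from which every later centre of the hirsutane half follows.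

Step 5
Reactants: 8 resolved ammonium salt
Product: 10 2,7-dimethyl-3-oxotricyclo[3.3.0.0(2,8)]octane-7-carboxylic acid (CO2H cis to H1/H5/H8), via (1S,2S,4R)-acid 9 (not isolated)
Conditions: 1 M HCl/EtOAc (salt cleavage, acid used crude); then acetone (0.02 M, degassed), hν (Pyrex, λ > 290 nm), 23 °C
Reagents that add atoms: none
Why: Acetone-sensitised triplet excitation of the β,γ-enone of 9 lets the carbonyl carbon C7 bond to C6, the C1–C7 bond then breaks (1,2-acyl shift) and the resulting 1,3-diradical closes the C1–C5 bond, which is the oxa-di-π-methane rearrangement known for bicyclo[2.2.2]oct-5-en-2-ones. Ring A (C1–C2–C3–C4–C5) closes by radical recombination C1–C5 (3-exo closure of the cyclopropane) and is the cyclohexene ring C1–C6 made smaller by one atom, while ring B (C4–C5–C6–C7–C8) closes by the acyl shift that expels C1 from the ketone-bearing six-membered ring. The new centres at C1, C5 and C6 are dictated by the cage, because both new bonds can only form on its inner faces, so the diquinane is cis-fused and H5 ends up cis to H4 and to CO2H, whereas C2 and C4 are not touched. The step needs the triplet pathway and not the singlet 1,3-acyl shift to a cyclobutanone, which the sensitiser used as solvent and the filtered light should secure. Regiochemistry is unambiguous because C1 is the only sp3 carbon flanked by both the carbonyl and the alkene.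

Step 6
Reactants: 10 cyclopropyl keto acid
Product: 12 cis-fused 2,4-dimethyl-5-oxo-4-(prop-2-en-1-yl)octahydropentalene-2-carboxylic acid (CO2H and allyl cis to H3a/H6a), via dilithium enolate 11 (not isolated)
Conditions: Li (3.3 equiv), NH3(l)/THF, −78 °C; allyl bromide (5 equiv), −78 to −33 °C; NH4Cl, then 1 M HCl
Reagents that add atoms: allyl bromide, C=CCBr
Why: Dissolving-metal reduction cleaves the cyclopropane bond C2–C8 that overlaps with the carbonyl π system and so delivers the C2–C3 enolate regiospecifically, and allylation of this enolate on the convex face of the cis-bicyclo[3.3.0]octane, cis to the ring-fusion hydrogens, sets the quaternary centre (reductive alkylation of a cyclopropyl ketone).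

Step 7
Reactants: 12 allyl keto acid
Product: 13 cis-fused 2,4-dimethyl-5-oxo-4-(2-oxopropyl)octahydropentalene-2-carboxylic acid
Conditions: PdCl2 (10 mol %), CuCl (1 equiv), O2 (1 atm), DMF/H2O 7:1, 23 °C
Reagents that add atoms: water, O
Why: Tsuji–Wacker oxidation of the terminal alkene gives the methyl ketone with Markovnikov selectivity and touches no stereocentre.

Step 8
Reactants: 13 1,4-diketone acid
Product: 14 2,3b-dimethyl-5-oxo-2,3,3a,3b,4,5,7,7a-octahydro-1H-cyclopenta[a]pentalene-2-carboxylic acid (H3a and H7a cis; CO2H cis to both; 3b-CH3 trans to H3a)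
Conditions: KOH, EtOH, 78 °C; then 1 M HCl
Reagents that add atoms: none
Why: Intramolecular aldol condensation, in which the methyl ketone enolate attacks the ring ketone and dehydration gives the bicyclo[3.3.0]oct-1-en-3-one unit of ring C, the alternative aldol to a strained bridged ketol being reversible.

Step 9
Reactants: 14 triquinane enone acid
Product: 15 6,6a-epoxide of 14 (epoxide oxygen cis to the 3b-CH3)
Conditions: 30% H2O2, NaOH, MeOH/H2O, 0 °C to 23 °C; then 1 M HCl to pH 3
Reagents that add atoms: hydrogen peroxide, OO
Why: Weitz–Scheffer nucleophilic epoxidation of the enone, with hydroperoxide adding to C6a on the convex face (cis to the 3b-methyl), the only mode that keeps rings B and C cis-fused.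

Step 10
Reactants: 15 epoxy ketone acid
Product: 16 6-hydroxy-2,3b-dimethyl-5-oxo-2,3,3a,3b,4,5,7,7a-octahydro-1H-cyclopenta[a]pentalene-2-carboxylic acid (diosphenol; ring A/B stereochemistry as in 14)
Conditions: p-TsOH·H2O (0.2 equiv), toluene, 80 °C
Reagents that add atoms: none
Why: Acid-catalysed isomerisation of an α,β-epoxy ketone to a diosphenol: the epoxide opens at the tertiary C6a and loss of the C6 proton gives the conjugated 2-hydroxy-enone, the stable tautomer of the 1,2-dione.

Step 11
Reactants: 17 4-methyl-3,6-dihydro-2H-pyran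
Product: 18 (Z)-[(5-bromo-3-methylpent-3-en-1-yl)oxy]trimethylsilane
Conditions: Me3SiBr (1.05 equiv), CH2Cl2, −40 to 0 °C; used crude
Reagents that add atoms: bromotrimethylsilane, C[Si](C)(C)Br
Why: Silyl halide cleavage of an ether, in which O-silylation is followed by SN2 attack of bromide at the allylic CH2, so the Z geometry is inherited from the six-membered ring.

Step 12
Reactants: 18 allylic bromide
Product: 20 methyl (Z)-7-hydroxy-5-methylhept-4-enoate, via silyl ether ester 19 (not isolated)
Conditions: MeOAc, LDA, THF, −78 °C; 18, DMPU, −78 to −30 °C; then 1 M HCl, 0 °C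
Reagents that add atoms: methyl acetate, COC(C)=O
Why: Alkylation of the lithium enolate of methyl acetate by the primary allylic bromide (SN2, alkene geometry kept), with the silyl ether cleaved in the acidic work-up.

Step 13
Reactants: 20 hydroxy ester
Product: 21 methyl (Z)-7-iodo-5-methylhept-4-enoate
Conditions: I2, PPh3, imidazole, CH2Cl2, 0 °C
Reagents that add atoms: iodine, II
Why: Appel-type substitution of the primary alcohol by iodide (SN2), to which ester and Z alkene are inert.

Step 14
Reactants: 22 3,3-dimethylcyclobutan-1-one; 23 (S)-1-amino-2-(methoxymethyl)pyrrolidine (SAMP)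
Product: 24 SAMP hydrazone of 3,3-dimethylcyclobutan-1-one
Conditions: neat, 60 °C, then removal of water in vacuo
Reagents that add atoms: none
Why: Condensation of ketone and hydrazine to the hydrazone; the ketone is symmetric, so no isomers arise.

Step 15
Reactants: 24 SAMP hydrazone; 21 iodo ester
Product: 26 SAMP hydrazone of methyl (Z)-7-[(1R)-2,2-dimethyl-4-oxocyclobutyl]-5-methylhept-4-enoate, via lithium azaenolate 25 (not isolated)
Conditions: LDA, THF, 0 °C; then −100 °C, 21; to −20 °C
Reagents that add atoms: none
Why: SAMP-hydrazone α-alkylation, in which the primary iodide attacks the chelated lithium azaenolate on the face left open by the (S)-auxiliary and gives the (R) α-centre (the sense known for cyclic ketones), and at −100 °C alkylation should outrun attack on the methyl ester.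

Step 16
Reactants: 26 alkylated hydrazone
Product: 27 methyl (Z)-7-[(1R)-2,2-dimethyl-4-oxocyclobutyl]-5-methylhept-4-enoate
Conditions: sat. aq. oxalic acid, Et2O, 23 °C
Reagents that add atoms: water, O
Why: Two-phase hydrolysis of the hydrazone with oxalic acid, a mild method that should leave the α-stereocentre, the ester and the alkene untouched and return the auxiliary as its oxalate.

Step 17
Reactants: 27 keto ester
Product: 29 (1S,4Z,9R)-4,11,11-trimethylbicyclo[7.2.0]undec-4-en-8-one, via cyclic enol ether 28 (not isolated)
Conditions: TiCl3/LiAlH4, Et3N, DME, 85 °C, slow addition of 27 (high dilution); then 1 M HCl/THF; then NaOMe, MeOH, 23 °C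
Reagents that add atoms: water, O
Why: Titanium-induced keto ester cyclisation (McMurry-type), in which low-valent titanium couples the cyclobutanone carbon with the ester carbonyl to a cyclic enol ether, a ring closure known for this nine-membered skeleton, and acid hydrolysis followed by base equilibration gives the ketone with the thermodynamically preferred trans ring junction, which sets C9 relative to C1.

Step 18
Reactants: 29 nor-ketone
Product: 30 (1S,4Z,9R)-4,11,11-trimethyl-8-methylidenebicyclo[7.2.0]undec-4-ene
Conditions: Ph3PCH3Br, KOtBu, THF, 0 to 50 °C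
Reagents that add atoms: methyltriphenylphosphonium bromide, C[P+](c1ccccc1)(c1ccccc1)c1ccccc1.[Br-]
Why: Wittig methylenation of the ketone, in which the basic ylide can only equilibrate C9 towards the favoured trans junction.

Step 19
Reactants: 16 hirsutane diosphenol acid; 30 (1S,9R)-isocaryophyllene
Product: 32 target CNP0483070.2, via 4-methylidene dione 31 (not isolated)
Conditions: (CH2O)n (2 equiv), pyrrolidine/AcOH (20 mol % each), 30 (2 equiv), 1,4-dioxane, 90 °C, sealed tube
Reagents that add atoms: paraformaldehyde (as formaldehyde), C=O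
Why: Amine-catalysed Knoevenagel condensation of formaldehyde at C4 of 16 (the only CH2 next to the enolised 1,2-dione) gives an o-quinone-methide-type 1-oxadiene that should add to the electron-rich Z C4=C5 bond of 30 in an inverse-demand oxa-Diels–Alder reaction, with oxygen bonding to the tertiary carbon, suprafacial addition fixing the cis ring junction, attack on the alkene face anti to the gem-dimethyl arm (C11) of the cyclobutane setting both new centres relative to C1 and C9, and final ketonisation placing H6a cis to the 3b-methyl (the cis-fused diquinane is the thermodynamic form).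

**Compound list**

1 | 2-methoxy-5-methylphenol | Cc1ccc(OC)c(O)c1 | starting material
2 | methyl methacrylate | C=C(C)C(=O)OC | starting material
3 | 6,6-dimethoxy-3-methylcyclohexa-2,4-dien-1-one (masked o-benzoquinone) | O=C1C=C(C)C=CC1(OC)OC | intermediate (not isolated)
4 | racemic methyl 8,8-dimethoxy-2,6-dimethyl-7-oxobicyclo[2.2.2]oct-5-ene-2-carboxylate, CO2Me syn to the C5=C6 bridge (one enantiomer drawn) | O=C1C(OC)(OC)[C@H]2C[C@](C)(C(=O)OC)[C@@H]1C(C)=C2 | intermediate
5 | racemic methyl 2,6-dimethyl-7-oxobicyclo[2.2.2]oct-5-ene-2-carboxylate, same relative configuration (one enantiomer drawn) | O=C1C[C@H]2C[C@](C)(C(=O)OC)[C@@H]1C(C)=C2 | intermediate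
6 | racemic 2,6-dimethyl-7-oxobicyclo[2.2.2]oct-5-ene-2-carboxylic acid (one enantiomer drawn) | O=C1C[C@H]2C[C@](C)(C(=O)O)[C@@H]1C(C)=C2 | intermediate
7 | 1-phenylethylamine (single enantiomer; amine stereochemistry not shown here or in 8) | CC(N)c1ccccc1 | starting material
8 | 1-phenylethylammonium (1S,2S,4R)-2,6-dimethyl-7-oxobicyclo[2.2.2]oct-5-ene-2-carboxylate | O=C1C[C@H]2C[C@](C)(C(=O)[O-])[C@@H]1C(C)=C2.CC([NH3+])c1ccccc1 | intermediate
9 | (1S,2S,4R)-2,6-dimethyl-7-oxobicyclo[2.2.2]oct-5-ene-2-carboxylic acid | O=C1C[C@H]2C[C@](C)(C(=O)O)[C@@H]1C(C)=C2 | intermediate (not isolated)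
10 | 2,7-dimethyl-3-oxotricyclo[3.3.0.0(2,8)]octane-7-carboxylic acid, CO2H cis to H1, H5 and H8, single enantiomer | O=C1C[C@H]2C[C@](C)(C(=O)O)[C@@H]3[C@H]2[C@]13C | intermediate
11 | dilithium enolate carboxylate from 10 (C4=C5 enolate of the octahydropentalene) | [Li+].[Li+].[O-]C1=C(C)[C@@H]2C[C@@](C)(C(=O)[O-])C[C@@H]2C1 | intermediate (not isolated)
12 | cis-fused 2,4-dimethyl-5-oxo-4-(prop-2-en-1-yl)octahydropentalene-2-carboxylic acid, CO2H and allyl cis to H3a/H6a | O=C1C[C@H]2C[C@](C)(C(=O)O)C[C@H]2[C@@]1(CC=C)C | intermediate
13 | cis-fused 2,4-dimethyl-5-oxo-4-(2-oxopropyl)octahydropentalene-2-carboxylic acid | O=C1C[C@H]2C[C@](C)(C(=O)O)C[C@H]2[C@@]1(CC(C)=O)C | intermediate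
14 | 2,3b-dimethyl-5-oxo-2,3,3a,3b,4,5,7,7a-octahydro-1H-cyclopenta[a]pentalene-2-carboxylic acid, H3a/H7a cis, CO2H cis to both, 3b-CH3 trans to H3a | C1C(=O)C=C2C[C@H]3C[C@](C)(C(=O)O)C[C@H]3[C@]12C | intermediate
15 | 6,6a-epoxide of 14, oxygen cis to the 3b-CH3 | C1C(=O)[C@H]2O[C@]23C[C@H]4C[C@](C)(C(=O)O)C[C@H]4[C@]13C | intermediate
16 | 6-hydroxy-2,3b-dimethyl-5-oxo-2,3,3a,3b,4,5,7,7a-octahydro-1H-cyclopenta[a]pentalene-2-carboxylic acid (diosphenol) | C1C(=O)C(O)=C2C[C@H]3C[C@](C)(C(=O)O)C[C@H]3[C@]12C | intermediate
17 | 4-methyl-3,6-dihydro-2H-pyran | CC1=CCOCC1 | starting material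
18 | (Z)-[(5-bromo-3-methylpent-3-en-1-yl)oxy]trimethylsilane | C[Si](C)(C)OCC/C(C)=C\CBr | intermediate
19 | methyl (Z)-5-methyl-7-[(trimethylsilyl)oxy]hept-4-enoate | COC(=O)CC/C=C(/C)CCO[Si](C)(C)C | intermediate (not isolated)
20 | methyl (Z)-7-hydroxy-5-methylhept-4-enoate | COC(=O)CC/C=C(/C)CCO | intermediate
21 | methyl (Z)-7-iodo-5-methylhept-4-enoate | COC(=O)CC/C=C(/C)CCI | intermediate
22 | 3,3-dimethylcyclobutan-1-one | O=C1CC(C)(C)C1 | starting material
23 | (S)-1-amino-2-(methoxymethyl)pyrrolidine (SAMP) | COC[C@@H]1CCCN1N | starting material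
24 | SAMP hydrazone of 3,3-dimethylcyclobutan-1-one | COC[C@@H]1CCCN1N=C1CC(C)(C)C1 | intermediate
25 | lithium azaenolate of 24 | [Li+].COC[C@@H]1CCCN1[N-]C1=CC(C)(C)C1 | intermediate (not isolated)
26 | SAMP hydrazone of methyl (Z)-7-[(1R)-2,2-dimethyl-4-oxocyclobutyl]-5-methylhept-4-enoate | COC[C@@H]1CCCN1N=C1CC(C)(C)[C@H]1CC/C(C)=C\CCC(=O)OC | intermediate
27 | methyl (Z)-7-[(1R)-2,2-dimethyl-4-oxocyclobutyl]-5-methylhept-4-enoate | O=C1CC(C)(C)[C@H]1CC/C(C)=C\CCC(=O)OC | intermediate
28 | (1R,4Z)-8-methoxy-4,11,11-trimethylbicyclo[7.2.0]undeca-4,8-diene (cyclic enol ether) | COC1=C2CC(C)(C)[C@H]2CC/C(C)=C\CC1 | intermediate (not isolated)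
29 | (1S,4Z,9R)-4,11,11-trimethylbicyclo[7.2.0]undec-4-en-8-one | O=C1CC/C=C(/C)CC[C@H]2[C@H]1CC2(C)C | intermediate
30 | (1S,4Z,9R)-4,11,11-trimethyl-8-methylidenebicyclo[7.2.0]undec-4-ene (isocaryophyllene of the 1S,9R series) | C=C1CC/C=C(/C)CC[C@H]2[C@H]1CC2(C)C | intermediate
31 | 6-hydroxy-2,3b-dimethyl-4-methylidene-5-oxo-2,3,3a,3b,4,5,7,7a-octahydro-1H-cyclopenta[a]pentalene-2-carboxylic acid | C=C1C(=O)C(O)=C2C[C@H]3C[C@](C)(C(=O)O)C[C@H]3[C@]12C | intermediate (not isolated)
32 | CNP0483070.2, pyran-fused hirsutane–isocaryophyllane acid | C=C1CC[C@H]2CC3=C(O[C@@]2(C)CC[C@H]2[C@H]1CC2(C)C)C(=O)[C@@H]1C[C@H]2C[C@](C)(C(=O)O)C[C@H]2[C@]31C | target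

**Step count and risks**

Total step count: 19. Longest linear sequence: 11 steps (steps 1 to 10, then 19); the terpene branch is steps 11 to 18.

Steps most likely to fail:

1. Step 19. The heterodiene may add to the exocyclic C8=CH2 bond of 30 or to the wrong alkene face, or oligomerise before it is trapped (site and facial selectivity, short lifetime of the heterodiene). Fallback, setting out from 16 and 29 and returning at 32: the three-component cycloaddition is run with nor-ketone 29, whose Z ring alkene is its only C=C bond, to give the nor-ketone cycloadduct F1. The exocyclic methylene is then introduced last by Wittig reaction with excess Ph3P=CH2 in THF; the first equivalents deprotonate CO2H and the acidic H6a, so the ring-C carbonyl is masked as its enolate and only the C8 ketone should be olefinated, and acidic work-up gives 32.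

2. Step 17. The nine-membered ring may fail to close (intermolecular coupling or plain reduction of the cyclobutanone), and C1 may epimerise under the Lewis acidic and basic conditions. Fallback, setting out from 24 and returning at 29: 24 is alkylated (LDA, then 4-bromo-2-methylbut-1-ene) to the SAMP hydrazone F2, which oxalic acid hydrolyses to the cyclobutanone F3. Wittig reaction with Ph3P=CHOMe gives the enol ether F4, and aqueous HCl followed by K2CO3/MeOH the trans aldehyde F5. But-3-enylmagnesium bromide gives the alcohol F6 and Dess–Martin oxidation the dienone F7. Ring-closing metathesis (second-generation Grubbs catalyst, toluene, high dilution, 80 °C) then closes the ring at C4=C5, where the nine-membered ring admits only the Z alkene, to give 29.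

3. Step 6. Over-reduction of the ketone, proton transfer that moves the enolate to the other α-carbon before C-allylation, or O-allylation may erode the reductive alkylation. Fallback, setting out from 10 and returning at 12: the cyclopropane is cleaved by Bu3SnH/AIBN (benzene, 80 °C) to the keto acid F8. Me3SiCl/Et3N in DMF at 130 °C gives, under equilibrating conditions, the more substituted silyl enol ether as the bis-silyl derivative F9. MeLi (2 equiv, THF, 0 °C) regenerates the tetrasubstituted lithium enolate, which allyl bromide alkylates on the convex face to give 12 after acidic work-up.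

**Further compounds**

F1 | step 19 | nor-ketone cycloadduct (32 with a C8 ketone in place of the exocyclic C=CH2) | O=C1CC[C@H]2CC3=C(O[C@@]2(C)CC[C@H]2[C@H]1CC2(C)C)C(=O)[C@@H]1C[C@H]2C[C@](C)(C(=O)O)C[C@H]2[C@]31C
F2 | step 17 | SAMP hydrazone of (R)-3,3-dimethyl-2-(3-methylbut-3-en-1-yl)cyclobutan-1-one | COC[C@@H]1CCCN1N=C1CC(C)(C)[C@H]1CCC(C)=C
F3 | step 17 | (R)-3,3-dimethyl-2-(3-methylbut-3-en-1-yl)cyclobutan-1-one | O=C1CC(C)(C)[C@H]1CCC(C)=C
F4 | step 17 | (R)-1-(methoxymethylidene)-3,3-dimethyl-2-(3-methylbut-3-en-1-yl)cyclobutane (E/Z mixture) | COC=C1CC(C)(C)[C@H]1CCC(C)=C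
F5 | step 17 | (1R,2S)-3,3-dimethyl-2-(3-methylbut-3-en-1-yl)cyclobutane-1-carbaldehyde (trans) | O=C[C@@H]1CC(C)(C)[C@H]1CCC(C)=C
F6 | step 17 | 1-[(1R,2S)-3,3-dimethyl-2-(3-methylbut-3-en-1-yl)cyclobutyl]pent-4-en-1-ol (carbinol epimers) | C=CCCC(O)[C@@H]1CC(C)(C)[C@H]1CCC(C)=C
F7 | step 17 | 1-[(1R,2S)-3,3-dimethyl-2-(3-methylbut-3-en-1-yl)cyclobutyl]pent-4-en-1-one | C=CCCC(=O)[C@@H]1CC(C)(C)[C@H]1CCC(C)=C
F8 | step 6 | cis-fused 2,4-dimethyl-5-oxooctahydropentalene-2-carboxylic acid (C4 epimers) | O=C1C[C@H]2C[C@](C)(C(=O)O)C[C@H]2C1C
F9 | step 6 | trimethylsilyl ester of the C4=C5 trimethylsilyl enol ether of F8 | C[Si](C)(C)OC1=C(C)[C@@H]2C[C@@](C)(C(=O)O[Si](C)(C)C)C[C@@H]2C1
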